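**Retrosynthetic overview**
- The target comes from its bis-PMB ether by DDQ, that from the free C8 alcohol by acylation, and that from the C8 silyl ether of the lactone.
- Only one ring-forming step: a CrCl2 Barbier allylation of an acyclic bromo-enoate/enal closes the ten-membered carbocycle (C6–C7, setting C6 and C7), and the γ-lactone closes onto it in the same flask.
- The bromo-enal comes from a C1–C10 dialdehyde by Morita–Baylis–Hillman reaction and SN2' bromination; the dialdehyde comes from a Negishi union (C3–C4) of an alkyl iodide with a (Z)-vinyl iodide made from but-2-yne-1,4-diol.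
- Key step: the alkyl iodide fragment comes from a one-flask 1,2-metalate shift on a lithiated 2,3-dihydrofuran cuprate (PMBOCH2 migrates from Cu to C10, the ring opens, C1=C10 geometry is fixed), captured by (R)-glycidyl trityl ether (C9–C10 bond, C8 stereocentre).

Assumption: the target is taken exactly as drawn; atoms carry germacrane numbers (lactone O on C6, ester O on C8, C14 on C10, C15 on C4), i.e. 6R,7R,8R with C2/C9 cis on C1=C10 and C3/C6 cis on C4=C5 (both E by CIP); Bu3SnCH2OPMB and trityl-protected glycidol are taken as purchasable (PMB = 4-methoxybenzyl, Tr = trityl, TBS = tert-butyldimethylsilyl).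

**Route**

Step 1
Reactants: 1 2,3-dihydrofuran; 2 (R)-glycidyl trityl ether
Product: 6 (2R,4E)-4-{[(4-methoxybenzyl)oxy]methyl}-1-(trityloxy)hept-4-ene-2,7-diol, via lithiated dihydrofuran 3 (not isolated), via cuprate ate complex 4 (not isolated), via ring-opened alkenylcuprate 5 (not isolated)
Conditions: 1, t-BuLi, THF, −78 → 0 °C; added to Li[Cu(CH2OPMB)2] (from Bu3SnCH2OPMB 2 equiv, n-BuLi, THF, −78 °C, then CuBr·SMe2), −78 → 0 °C; then 2, −30 → 0 °C; aq NH4Cl
Reagents that add atoms: tributyl{[(4-methoxybenzyl)oxy]methyl}stannane (CCCC[Sn](CCCC)(CCCC)COCc1ccc(OC)cc1)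
Why: Proposed new method: a 1,2-metalate shift of an α-alkoxyalkenyl cuprate with an α-alkoxymethyl migrating group and in-flask epoxide capture; in ate complex 4 the PMBOCH2 ligand migrates from copper to the adjacent carbenoid carbon C10 anti to the ring C–O bond, which leaves as the alkoxide (inversion at the alkenyl carbon; anionic, stepwise, no cyclic electron reorganisation), so C14 ends trans and copper cis to the C2 chain, and the Gilman-type cuprate 5 then opens the CH2 terminus of 2 with retention at the alkenyl carbon, giving C2/C9 cis while C8 (R) is carried over untouched from 2; the closest known reaction type is the Kocienski 1,2-metalate rearrangement of 5-lithio-2,3-dihydrofuran-derived cuprates with alkyl, silyl or stannyl migrating groups and alkyl halide capture, together with epoxide opening by alkenylcuprates.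

Step 2
Reactants: 6 (2R,4E)-4-{[(4-methoxybenzyl)oxy]methyl}-1-(trityloxy)hept-4-ene-2,7-diol
Product: 7 (2R,4E)-7-iodo-4-{[(4-methoxybenzyl)oxy]methyl}-1-(trityloxy)hept-4-en-2-ol
Conditions: PPh3, I2, imidazole, CH2Cl2, 0 °C
Reagents that add atoms: iodine (II)
Why: Appel-type iodination is selective for the unhindered primary homoallylic hydroxyl over the secondary C8 hydroxyl next to CH2OTr, and no stereocentre is touched.

Step 3
Reactants: 7 (2R,4E)-7-iodo-4-{[(4-methoxybenzyl)oxy]methyl}-1-(trityloxy)hept-4-en-2-ol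
Product: 8 tert-butyl{[(2R,4E)-7-iodo-4-{[(4-methoxybenzyl)oxy]methyl}-1-(trityloxy)hept-4-en-2-yl]oxy}dimethylsilane
Conditions: TBSOTf, 2,6-lutidine, CH2Cl2, −78 → 0 °C
Reagents that add atoms: tert-butyldimethylsilyl trifluoromethanesulfonate (CC(C)(C)[Si](C)(C)OS(=O)(=O)C(F)(F)F)
Why: Silylation with the silyl triflate and a hindered base is fast at low temperature and spares the primary iodide, trityl and PMB ethers; a silyl ether rather than the final ester is used at O8 because an acyl group there would migrate to the C7 hydroxyl in step 9 and could be eliminated from the allylmetal in step 11.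

Step 4
Reactants: 9 but-2-yne-1,4-diol
Product: 10 4-[(4-methoxybenzyl)oxy]but-2-yn-1-ol
Conditions: NaH (1 equiv), PMBCl, Bu4NI (cat.), THF/DMF, 0 → 25 °C, diol in excess
Reagents that add atoms: 4-methoxybenzyl chloride (COc1ccc(CCl)cc1)
Why: Williamson monoetherification of the symmetric diol, used in excess to suppress the bis-ether.

Step 5
Reactants: 10 4-[(4-methoxybenzyl)oxy]but-2-yn-1-ol
Product: 12 (2Z)-3-iodo-4-[(4-methoxybenzyl)oxy]but-2-en-1-ol, via cyclic vinylalanate 11 (not isolated)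
Conditions: NaAlH2(OCH2CH2OMe)2, THF, 0 → 25 °C; then I2, THF, −78 → 0 °C; aq KNaC4H4O6
Reagents that add atoms: iodine (II)
Why: Hydroxyl-directed trans-hydroalumination (Corey trisubstituted-olefin synthesis) delivers H to C5 and aluminium to C4 through a five-membered alanate, and iodinolysis with retention puts iodine cis to C6, which fixes the C4=C5 geometry.

Step 6
Reactants: 8 tert-butyl{[(2R,4E)-7-iodo-4-{[(4-methoxybenzyl)oxy]methyl}-1-(trityloxy)hept-4-en-2-yl]oxy}dimethylsilane; 12 (2Z)-3-iodo-4-[(4-methoxybenzyl)oxy]but-2-en-1-ol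
Product: 14 (2E,6E,9R)-9-[(tert-butyldimethylsilyl)oxy]-3,7-bis{[(4-methoxybenzyl)oxy]methyl}-10-(trityloxy)deca-2,6-dien-1-ol, via alkylzinc iodide 13 (not isolated)
Conditions: 8, Zn dust, LiCl, THF, 40 °C; then 12, Pd(OAc)2 (3 mol %), SPhos (6 mol %), THF, 25 °C
Reagents that add atoms: none
Why: Negishi sp3–sp2 cross-coupling: zinc inserts into the primary C–I bond and zerovalent palladium couples the alkylzinc with the vinyl iodide with retention of alkene geometry, so C3 ends cis to C6; alkylzinc halides tolerate the free hydroxyl and the silyl, trityl and PMB ethers.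

Step 7
Reactants: 14 (2E,6E,9R)-9-[(tert-butyldimethylsilyl)oxy]-3,7-bis{[(4-methoxybenzyl)oxy]methyl}-10-(trityloxy)deca-2,6-dien-1-ol
Product: 15 (2E,6E,9R)-9-[(tert-butyldimethylsilyl)oxy]-3,7-bis{[(4-methoxybenzyl)oxy]methyl}deca-2,6-diene-1,10-diol
Conditions: CSA (10 mol %), MeOH/CH2Cl2 1:1, 0 °C
Reagents that add atoms: none
Why: Acid-catalysed solvolysis of the trityl ether (the trityl cation is trapped by methanol) is fast at 0 °C, where the secondary TBS ether and the PMB ethers are stable.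

Step 8
Reactants: 15 (2E,6E,9R)-9-[(tert-butyldimethylsilyl)oxy]-3,7-bis{[(4-methoxybenzyl)oxy]methyl}deca-2,6-diene-1,10-diol
Product: 16 (2E,6E,9R)-9-[(tert-butyldimethylsilyl)oxy]-3,7-bis{[(4-methoxybenzyl)oxy]methyl}deca-2,6-dienedial
Conditions: TEMPO (20 mol %), PhI(OAc)2 (2.4 equiv), CH2Cl2, 25 °C
Reagents that add atoms: none
Why: Oxoammonium (TEMPO/PhI(OAc)2) oxidation converts both primary alcohols to aldehydes without over-oxidation, without epimerising C8 and without isomerising the alkenes.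

Step 9
Reactants: 16 (2E,6E,9R)-9-[(tert-butyldimethylsilyl)oxy]-3,7-bis{[(4-methoxybenzyl)oxy]methyl}deca-2,6-dienedial; 17 methyl acrylate
Product: 18 methyl (4R,6E,10E)-4-[(tert-butyldimethylsilyl)oxy]-3-hydroxy-6,10-bis{[(4-methoxybenzyl)oxy]methyl}-2-methylidene-12-oxododeca-6,10-dienoate (mixture of C3 epimers)
Conditions: DABCO (1 equiv), 17 (10 equiv), MeOH, 25 °C
Reagents that add atoms: none
Why: Morita–Baylis–Hillman reaction: the DABCO-derived acrylate enolate adds only to the inductively activated α-silyloxy aldehyde (C7), the β,β-disubstituted enal (C6) being a very poor acceptor; the new carbinol is an inconsequential epimer mixture because it becomes sp2 in step 10.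

Step 10
Reactants: 18 methyl (4R,6E,10E)-4-[(tert-butyldimethylsilyl)oxy]-3-hydroxy-6,10-bis{[(4-methoxybenzyl)oxy]methyl}-2-methylidene-12-oxododeca-6,10-dienoate
Product: 19 methyl (2Z,4R,6E,10E)-2-(bromomethyl)-4-[(tert-butyldimethylsilyl)oxy]-6,10-bis{[(4-methoxybenzyl)oxy]methyl}-12-oxododeca-2,6,10-trienoate
Conditions: NBS, Me2S, CH2Cl2, 0 → 25 °C
Reagents that add atoms: N-bromosuccinimide (O=C1CCC(=O)N1Br)
Why: Corey–Kim-type activation of the allylic alcohol as an alkoxysulfonium salt and SN2' attack of bromide give the thermodynamically favoured (Z)-2-(bromomethyl)enoate (C8 trans to the ester), while the enal and the silyl and PMB ethers are inert.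

Step 11
Reactants: 19 methyl (2Z,4R,6E,10E)-2-(bromomethyl)-4-[(tert-butyldimethylsilyl)oxy]-6,10-bis{[(4-methoxybenzyl)oxy]methyl}-12-oxododeca-2,6,10-trienoate
Product: 21 8-O-TBS-14,15-di-O-PMB lactone, (3aS,4R,6E,10E,11aR)-4-[(tert-butyldimethylsilyl)oxy]-6,10-bis{[(4-methoxybenzyl)oxy]methyl}-3-methylidene-3a,4,5,8,9,11a-hexahydrocyclodeca[b]furan-2(3H)-one (same spatial arrangement at C6, C7, C8 as the target; 3aS only because O-silyl outranks), via chromium alkoxide 20 (not isolated)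
Conditions: CrCl2 (6 equiv), THF, 2 mM (syringe pump), 25 °C; aq work-up
Reagents that add atoms: none
Why: Nozaki–Hiyama-type Barbier macrocyclisation: divalent chromium turns the allylic bromide into an equilibrating allylchromium that adds at its γ-carbon C7 to the aldehyde C6 through a chair-like six-membered transition state with both ring arms equatorial, giving H6/H7 anti (trans-lactone after the chromium alkoxide attacks the adjacent methyl ester); with H8 held in the alkene plane by allylic strain, the aldehyde is expected to reach C7 anti to the C8–C9 bond and gauche to the silyloxy group, which places C11 and O8 on the same side (6R,7R, with 8R fixed).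

Step 12
Reactants: 21 8-O-TBS-14,15-di-O-PMB lactone
Product: 22 (3aR,4R,6E,10E,11aR)-4-hydroxy-6,10-bis{[(4-methoxybenzyl)oxy]methyl}-3-methylidene-3a,4,5,8,9,11a-hexahydrocyclodeca[b]furan-2(3H)-one
Conditions: HF·pyridine, pyridine, THF, 0 → 25 °C
Reagents that add atoms: none
Why: Buffered acidic fluoride desilylation frees O8 without basic fluoride, so the α-methylene lactone and the PMB ethers are untouched.

Step 13
Reactants: 22 (3aR,4R,6E,10E,11aR)-4-hydroxy-6,10-bis{[(4-methoxybenzyl)oxy]methyl}-3-methylidene-3a,4,5,8,9,11a-hexahydrocyclodeca[b]furan-2(3H)-one; 23 3-methylbutanoyl chloride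
Product: 24 (3aR,4R,6E,10E,11aR)-6,10-bis{[(4-methoxybenzyl)oxy]methyl}-3-methylidene-2-oxo-2,3,3a,4,5,8,9,11a-octahydrocyclodeca[b]furan-4-yl 3-methylbutanoate
Conditions: pyridine, DMAP (cat.), CH2Cl2, 0 °C
Reagents that add atoms: none
Why: DMAP-catalysed acylation of the only free hydroxyl proceeds with retention at C8, the two primary hydroxyls still being masked as PMB ethers.

Step 14
Reactants: 24 (3aR,4R,6E,10E,11aR)-6,10-bis{[(4-methoxybenzyl)oxy]methyl}-3-methylidene-2-oxo-2,3,3a,4,5,8,9,11a-octahydrocyclodeca[b]furan-4-yl 3-methylbutanoate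
Product: 25 (3aR,4R,6E,10E,11aR)-6,10-bis(hydroxymethyl)-3-methylidene-2-oxo-2,3,3a,4,5,8,9,11a-octahydrocyclodeca[b]furan-4-yl 3-methylbutanoate (target, CNP0199826.1)
Conditions: DDQ (2.5 equiv), CH2Cl2/pH 7 phosphate buffer, 0 °C
Reagents that add atoms: none
Why: Oxidative PMB cleavage (single-electron oxidation of the electron-rich benzyl ethers by DDQ, then hydrolysis of the oxocarbenium ions) releases both primary allylic alcohols under neutral conditions that leave the ester, the α-methylene lactone and the alkenes intact.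

**Compound list**

1 | 2,3-dihydrofuran | C1CC=CO1 | starting material
2 | (R)-glycidyl trityl ether, (2R)-2-[(triphenylmethoxy)methyl]oxirane | C1[C@@H](O1)COC(c2ccccc2)(c2ccccc2)c2ccccc2 | starting material
3 | 4,5-dihydrofuran-2-yllithium | [Li]C1=CCCO1 | intermediate
4 | dilithium (4,5-dihydrofuran-2-yl)bis{[(4-methoxybenzyl)oxy]methyl}cuprate | [Li+].[Li+].COc1ccc(COC[Cu-2](COCc2ccc(OC)cc2)C2=CCCO2)cc1 | intermediate
5 | dilithium salt of the ring-opened alkenyl(alkoxymethyl)cuprate alkoxide (Cu on C10 cis to the C2 chain, CH2OPMB trans) | [Li+].[Li+].[O-]CC/C=C(/COCc1ccc(OC)cc1)[Cu-]COCc1ccc(OC)cc1 | intermediate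
6 | (2R,4E)-4-{[(4-methoxybenzyl)oxy]methyl}-1-(trityloxy)hept-4-ene-2,7-diol | OCC/C=C(/COCc1ccc(OC)cc1)C[C@@H](O)COC(c1ccccc1)(c1ccccc1)c1ccccc1 | intermediate
7 | (2R,4E)-7-iodo-4-{[(4-methoxybenzyl)oxy]methyl}-1-(trityloxy)hept-4-en-2-ol | ICC/C=C(/COCc1ccc(OC)cc1)C[C@@H](O)COC(c1ccccc1)(c1ccccc1)c1ccccc1 | intermediate
8 | tert-butyl{[(2R,4E)-7-iodo-4-{[(4-methoxybenzyl)oxy]methyl}-1-(trityloxy)hept-4-en-2-yl]oxy}dimethylsilane | ICC/C=C(/COCc1ccc(OC)cc1)C[C@@H](O[Si](C)(C)C(C)(C)C)COC(c1ccccc1)(c1ccccc1)c1ccccc1 | intermediate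
9 | but-2-yne-1,4-diol | OCC#CCO | starting material
10 | 4-[(4-methoxybenzyl)oxy]but-2-yn-1-ol | OCC#CCOCc1ccc(OC)cc1 | intermediate
11 | sodium cyclic vinylalanate (2,5-dihydro-1,2-oxaluminole, Al on C4 and O6) | [Na+].COCCO[Al-]1(OCCOC)OCC=C1COCc1ccc(OC)cc1 | intermediate
12 | (2Z)-3-iodo-4-[(4-methoxybenzyl)oxy]but-2-en-1-ol | OC/C=C(\I)COCc1ccc(OC)cc1 | intermediate
13 | alkylzinc iodide of 8 (Zn at C3) | I[Zn]CC/C=C(/COCc1ccc(OC)cc1)C[C@@H](O[Si](C)(C)C(C)(C)C)COC(c1ccccc1)(c1ccccc1)c1ccccc1 | intermediate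
14 | (2E,6E,9R)-9-[(tert-butyldimethylsilyl)oxy]-3,7-bis{[(4-methoxybenzyl)oxy]methyl}-10-(trityloxy)deca-2,6-dien-1-ol | OC/C=C(/COCc1ccc(OC)cc1)CC/C=C(/COCc1ccc(OC)cc1)C[C@@H](O[Si](C)(C)C(C)(C)C)COC(c1ccccc1)(c1ccccc1)c1ccccc1 | intermediate
15 | (2E,6E,9R)-9-[(tert-butyldimethylsilyl)oxy]-3,7-bis{[(4-methoxybenzyl)oxy]methyl}deca-2,6-diene-1,10-diol | OC/C=C(/COCc1ccc(OC)cc1)CC/C=C(/COCc1ccc(OC)cc1)C[C@@H](O[Si](C)(C)C(C)(C)C)CO | intermediate
16 | (2E,6E,9R)-9-[(tert-butyldimethylsilyl)oxy]-3,7-bis{[(4-methoxybenzyl)oxy]methyl}deca-2,6-dienedial | O=C/C=C(/COCc1ccc(OC)cc1)CC/C=C(/COCc1ccc(OC)cc1)C[C@@H](O[Si](C)(C)C(C)(C)C)C=O | intermediate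
17 | methyl acrylate | C=CC(=O)OC | starting material
18 | methyl (4R,6E,10E)-4-[(tert-butyldimethylsilyl)oxy]-3-hydroxy-6,10-bis{[(4-methoxybenzyl)oxy]methyl}-2-methylidene-12-oxododeca-6,10-dienoate (C3 epimers) | O=C/C=C(/COCc1ccc(OC)cc1)CC/C=C(/COCc1ccc(OC)cc1)C[C@@H](O[Si](C)(C)C(C)(C)C)C(O)C(=C)C(=O)OC | intermediate
19 | methyl (2Z,4R,6E,10E)-2-(bromomethyl)-4-[(tert-butyldimethylsilyl)oxy]-6,10-bis{[(4-methoxybenzyl)oxy]methyl}-12-oxododeca-2,6,10-trienoate | O=C/C=C(/COCc1ccc(OC)cc1)CC/C=C(/COCc1ccc(OC)cc1)C[C@@H](O[Si](C)(C)C(C)(C)C)/C=C(\CBr)C(=O)OC | intermediate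
20 | ring-closed dichlorochromium alkoxide (O6–CrCl2) of the ten-membered hydroxy methyl ester, configured as the target at C6, C7, C8 | C=C(C(=O)OC)[C@H]1[C@H](O[Cr](Cl)Cl)/C=C(/COCc2ccc(OC)cc2)CC/C=C(/COCc2ccc(OC)cc2)C[C@H]1O[Si](C)(C)C(C)(C)C | intermediate
21 | 8-O-TBS-14,15-di-O-PMB lactone (see step 11) | C=C1C(=O)O[C@@H]2/C=C(/COCc3ccc(OC)cc3)CC/C=C(/COCc3ccc(OC)cc3)C[C@@H](O[Si](C)(C)C(C)(C)C)[C@@H]12 | intermediate
22 | 8-hydroxy-14,15-di-O-PMB lactone (see step 12) | C=C1C(=O)O[C@@H]2/C=C(/COCc3ccc(OC)cc3)CC/C=C(/COCc3ccc(OC)cc3)C[C@@H](O)[C@@H]12 | intermediate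
23 | 3-methylbutanoyl chloride (isovaleryl chloride) | CC(C)CC(=O)Cl | starting material
24 | 14,15-di-O-PMB ether of the target (see step 13) | C=C1C(=O)O[C@@H]2/C=C(/COCc3ccc(OC)cc3)CC/C=C(/COCc3ccc(OC)cc3)C[C@@H](OC(=O)CC(C)C)[C@@H]12 | intermediate
25 | CNP0199826.1 (see step 14) | C=C1C(=O)O[C@@H]2/C=C(/CO)CC/C=C(/CO)C[C@@H](OC(=O)CC(C)C)[C@@H]12 | target

**Step count and risks**

Total step count: 14 (steps 4 and 5 make the vinyl iodide fragment). Longest linear sequence: 12 steps (1, 2, 3, 6–14, from 2,3-dihydrofuran).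

Three steps most likely to fail:

Step 1 (the proposed new three-component 1,2-metalate shift). The risks are the thermal stability and migratory aptitude of the alkoxymethyl ligand and which ligand of cuprate 5 opens the epoxide. The fallback uses known reactions only, sets out from 2 and comes back at 6. The sodium salt of triethyl phosphonoacetate opens 2 at its CH2 and the alkoxide lactonises (NaH, THF then toluene, 90 °C) to (5R)-3-(diethoxyphosphoryl)-5-[(trityloxy)methyl]dihydrofuran-2(3H)-one F1. Horner–Wadsworth–Emmons reaction of F1 with 3-[(tert-butyldimethylsilyl)oxy]propanal (NaH, THF, 0 °C) gives (3E,5R)-3-{3-[(tert-butyldimethylsilyl)oxy]propylidene}-5-[(trityloxy)methyl]dihydrofuran-2(3H)-one F2, whose E geometry is the required C2/C9-cis arrangement. i-Bu2AlH (CH2Cl2, −78 → 0 °C) reduces the lactone to (2R,4E)-7-[(tert-butyldimethylsilyl)oxy]-4-(hydroxymethyl)-1-(trityloxy)hept-4-en-2-ol F3. The primary allylic hydroxyl is etherified selectively (NaH 1 equiv, PMBCl, Bu4NI, THF, 0 °C) to (2R,4E)-7-[(tert-butyldimethylsilyl)oxy]-4-{[(4-methoxybenzyl)oxy]methyl}-1-(trityloxy)hept-4-en-2-ol F4, and Bu4NF (THF, 0 °C) removes the silyl group to give 6.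

Step 9 (Morita–Baylis–Hillman reaction on the dialdehyde). The risks are a slow reaction, partial epimerisation of the α-silyloxy aldehyde by the amine and incomplete discrimination from the enal. The fallback sets out from 16 and comes back at 18, replacing amine catalysis by carbonyl addition of a preformed acrylate α-anion equivalent. Methyl propiolate is hydroaluminated (i-Bu2AlH, HMPA, THF, 0 °C) to methyl 2-(diisobutylalumanyl)prop-2-enoate F5. One equivalent of F5 adds at −40 °C within minutes to the more electrophilic α-silyloxy aldehyde of 16 and gives 18 after aqueous work-up.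

Step 11 (macrocyclisation). The ring closure is precedented for germacranolides, but the face of C7 attacked relative to the C8 silyl ether cannot be guaranteed; the step-11 model is an expectation, not a certainty. The fallback applies if the aldehyde instead adds anti to the silyloxy group (7,8-anti series). It sets out from 1 and comes back at 24: steps 1–3 and 6–12 are run with purchased (S)-glycidyl trityl ether in place of 2, and C8 is inverted at the end. This gives in turn the (2S)-enantiomer of 6 F6, the (2S)-iodide F7, its TBS ether F8, the derived alkylzinc iodide F9, the (9S)-dienol F10, the (9S)-diol F11, the (9S)-dialdehyde F12, the (4S) Baylis–Hillman adduct F13 and the (4S)-bromide F14. Ring closure with CrCl2 then gives the 8-epimeric chromium alkoxide F15 and the C8 epimer of 21 F16, and HF·pyridine gives the C8 epimer of 22 F17. Mitsunobu esterification of F17 (isovaleric acid, PPh3, DIAD, THF, 0 °C) inverts C8 and gives 24.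

Further compounds
F1 | step 1 | (5R)-3-(diethoxyphosphoryl)-5-[(trityloxy)methyl]dihydrofuran-2(3H)-one (C3 epimers) | CCOP(=O)(OCC)C1C[C@H](COC(c2ccccc2)(c2ccccc2)c2ccccc2)OC1=O
F2 | step 1 | (3E,5R)-3-{3-[(tert-butyldimethylsilyl)oxy]propylidene}-5-[(trityloxy)methyl]dihydrofuran-2(3H)-one | O=C1O[C@@H](COC(c2ccccc2)(c2ccccc2)c2ccccc2)C/C1=C\CCO[Si](C)(C)C(C)(C)C
F3 | step 1 | (2R,4E)-7-[(tert-butyldimethylsilyl)oxy]-4-(hydroxymethyl)-1-(trityloxy)hept-4-en-2-ol | CC(C)(C)[Si](C)(C)OCC/C=C(/CO)C[C@@H](O)COC(c1ccccc1)(c1ccccc1)c1ccccc1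
F4 | step 1 | (2R,4E)-7-[(tert-butyldimethylsilyl)oxy]-4-{[(4-methoxybenzyl)oxy]methyl}-1-(trityloxy)hept-4-en-2-ol | CC(C)(C)[Si](C)(C)OCC/C=C(/COCc1ccc(OC)cc1)C[C@@H](O)COC(c1ccccc1)(c1ccccc1)c1ccccc1
F5 | step 9 | methyl 2-(diisobutylalumanyl)prop-2-enoate | C=C(C(=O)OC)[Al](CC(C)C)CC(C)C
F6 | step 11 | (2S,4E)-4-{[(4-methoxybenzyl)oxy]methyl}-1-(trityloxy)hept-4-ene-2,7-diol | OCC/C=C(/COCc1ccc(OC)cc1)C[C@H](O)COC(c1ccccc1)(c1ccccc1)c1ccccc1
F7 | step 11 | (2S,4E)-7-iodo-4-{[(4-methoxybenzyl)oxy]methyl}-1-(trityloxy)hept-4-en-2-ol | ICC/C=C(/COCc1ccc(OC)cc1)C[C@H](O)COC(c1ccccc1)(c1ccccc1)c1ccccc1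
F8 | step 11 | tert-butyl{[(2S,4E)-7-iodo-4-{[(4-methoxybenzyl)oxy]methyl}-1-(trityloxy)hept-4-en-2-yl]oxy}dimethylsilane | ICC/C=C(/COCc1ccc(OC)cc1)C[C@H](O[Si](C)(C)C(C)(C)C)COC(c1ccccc1)(c1ccccc1)c1ccccc1
F9 | step 11 | alkylzinc iodide of F8 | I[Zn]CC/C=C(/COCc1ccc(OC)cc1)C[C@H](O[Si](C)(C)C(C)(C)C)COC(c1ccccc1)(c1ccccc1)c1ccccc1
F10 | step 11 | (2E,6E,9S)-9-[(tert-butyldimethylsilyl)oxy]-3,7-bis{[(4-methoxybenzyl)oxy]methyl}-10-(trityloxy)deca-2,6-dien-1-ol | OC/C=C(/COCc1ccc(OC)cc1)CC/C=C(/COCc1ccc(OC)cc1)C[C@H](O[Si](C)(C)C(C)(C)C)COC(c1ccccc1)(c1ccccc1)c1ccccc1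
F11 | step 11 | (2E,6E,9S)-9-[(tert-butyldimethylsilyl)oxy]-3,7-bis{[(4-methoxybenzyl)oxy]methyl}deca-2,6-diene-1,10-diol | OC/C=C(/COCc1ccc(OC)cc1)CC/C=C(/COCc1ccc(OC)cc1)C[C@H](O[Si](C)(C)C(C)(C)C)CO
F12 | step 11 | (2E,6E,9S)-9-[(tert-butyldimethylsilyl)oxy]-3,7-bis{[(4-methoxybenzyl)oxy]methyl}deca-2,6-dienedial | O=C/C=C(/COCc1ccc(OC)cc1)CC/C=C(/COCc1ccc(OC)cc1)C[C@H](O[Si](C)(C)C(C)(C)C)C=O
F13 | step 11 | methyl (4S,6E,10E)-4-[(tert-butyldimethylsilyl)oxy]-3-hydroxy-6,10-bis{[(4-methoxybenzyl)oxy]methyl}-2-methylidene-12-oxododeca-6,10-dienoate (C3 epimers) | O=C/C=C(/COCc1ccc(OC)cc1)CC/C=C(/COCc1ccc(OC)cc1)C[C@H](O[Si](C)(C)C(C)(C)C)C(O)C(=C)C(=O)OC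
F14 | step 11 | methyl (2Z,4S,6E,10E)-2-(bromomethyl)-4-[(tert-butyldimethylsilyl)oxy]-6,10-bis{[(4-methoxybenzyl)oxy]methyl}-12-oxododeca-2,6,10-trienoate | O=C/C=C(/COCc1ccc(OC)cc1)CC/C=C(/COCc1ccc(OC)cc1)C[C@H](O[Si](C)(C)C(C)(C)C)/C=C(\CBr)C(=O)OC
F15 | step 11 | C8 epimer of chromium alkoxide 20 | C=C(C(=O)OC)[C@H]1[C@H](O[Cr](Cl)Cl)/C=C(/COCc2ccc(OC)cc2)CC/C=C(/COCc2ccc(OC)cc2)C[C@@H]1O[Si](C)(C)C(C)(C)C
F16 | step 11 | C8 epimer of lactone 21 | C=C1C(=O)O[C@@H]2/C=C(/COCc3ccc(OC)cc3)CC/C=C(/COCc3ccc(OC)cc3)C[C@H](O[Si](C)(C)C(C)(C)C)[C@@H]12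
F17 | step 11 | C8 epimer of alcohol 22 | C=C1C(=O)O[C@@H]2/C=C(/COCc3ccc(OC)cc3)CC/C=C(/COCc3ccc(OC)cc3)C[C@H](O)[C@@H]12
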